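The 6,8-dioxabicyclo[3.2.2]nonan-7-one core hides a glycolate unit: ether oxygen O-8 sits on C-1, the α-carbon of the lactone, and C-1 bears the β-hydroxyl carbon C-2. Both bonds of this unit to the rest of the cage, O-8–C-9 and C-1–C-2, are made in one palladium-triggered domino from an acyclic tertiary ester of an allyl 2-hydroxymalonate that carries an allylic carbonate and an aldehyde: allylic etherification closes the 1,4-dioxan-2-one ring, then decarboxylation of the allyl ester unmasks the lactone enolate only at C-1, which bridges the ring by aldol addition. (R)-Linalool supplies C-5; the C-9 side chain follows by B-alkyl Suzuki coupling.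

Key step: step 15

Remark: core positions follow 6,8-dioxabicyclo[3.2.2]nonan-7-one numbering (C-1 quaternary α-carbon, C-2 carbinol, C-5 methyl-bearing bridgehead, O-6/C-7 lactone, O-8 ether, C-9 side-chain CH); TBS = tert-butyldimethylsilyl, TBDPS = tert-butyldiphenylsilyl; the malonate carbon of 19 to 23 is carried as a mixture of epimers because step 15 erases it.

Step 1
Reactants: 1 (R)-(−)-linalool
Product: 3 (4R)-4-methylhex-5-ene-1,4-diol, via lactol 2 (not isolated)
Conditions: O3 (1 equiv), CH2Cl2/MeOH, −78 °C; then NaBH4, −78 °C to rt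
Reagents that add atoms: ozone, O=[O+][O-]
Why: Chemoselective ozonolysis cleaves the electron-rich trisubstituted alkene much faster than the vinyl group, and borohydride reduces the resulting lactol to the diol without touching the stereocentre taken from linalool.

Step 2
Reactants: 3 (4R)-4-methylhex-5-ene-1,4-diol
Product: 4 (3R)-6-(TBS-oxy)-3-methylhex-1-en-3-ol
Conditions: TBSCl, imidazole, DMF, 0 °C
Reagents that add atoms: tert-butyldimethylsilyl chloride, CC(C)(C)[Si](C)(C)Cl
Why: Silyl ether formation is selective for the primary over the tertiary hydroxyl.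

Step 3
Reactants: 4 (3R)-6-(TBS-oxy)-3-methylhex-1-en-3-ol; 5 allyl methyl carbonate (3 equiv)
Product: 6 (2E,4R)-7-(TBS-oxy)-4-hydroxy-4-methylhept-2-en-1-yl methyl carbonate
Conditions: second-generation Hoveyda–Grubbs catalyst (5 mol %), CH2Cl2, 40 °C
Reagents that add atoms: none
Why: Olefin cross-metathesis of the hindered vinyl carbinol with an excess of the unhindered partner gives the (E)-allylic carbonate under thermodynamic control and leaves the tertiary centre untouched.

Step 4
Reactants: 7 Meldrum's acid; 8 allyl alcohol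
Product: 9 allyl hydrogen malonate
Conditions: toluene, 100 °C
Reagents that add atoms: none
Why: Thermal alcoholysis of Meldrum's acid (acylketene route) gives the malonic half ester with loss of acetone.

Step 5
Reactants: 6 (2E,4R)-7-(TBS-oxy)-4-hydroxy-4-methylhept-2-en-1-yl methyl carbonate; 9 allyl hydrogen malonate
Product: 10 (2E,4R)-7-(TBS-oxy)-1-[(methoxycarbonyl)oxy]-4-methylhept-2-en-4-yl prop-2-en-1-yl propanedioate
Conditions: DCC, DMAP (cat.), CH2Cl2, 0 °C to rt
Reagents that add atoms: none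
Why: Carbodiimide activation of a malonic half ester (Steglich-type esterification) passes through an acylketene, which acylates even a tertiary alcohol.

Step 6
Reactants: 11 (3-bromopropoxy)(tert-butyl)dimethylsilane
Product: 12 [3-(TBS-oxy)propyl]triphenylphosphonium bromide
Conditions: PPh3, MeCN, 80 °C
Reagents that add atoms: triphenylphosphine, c1ccc(cc1)P(c1ccccc1)c1ccccc1
Why: SN2 quaternisation of the phosphine by the primary bromide gives the Wittig salt.

Step 7
Reactants: 13 hydroxyacetone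
Product: 14 1-(TBDPS-oxy)propan-2-one
Conditions: TBDPSCl, imidazole, CH2Cl2, 0 °C to rt
Reagents that add atoms: tert-butyldiphenylsilyl chloride, CC(C)(C)[Si](Cl)(c1ccccc1)c1ccccc1
Why: Silyl ether formation on the primary hydroxyl gives the α-silyloxy ketone needed for the Z-selective olefination.

Step 8
Reactants: 12 [3-(TBS-oxy)propyl]triphenylphosphonium bromide; 14 1-(TBDPS-oxy)propan-2-one
Product: 16 (2Z)-5-(TBS-oxy)-1-(TBDPS-oxy)-2-methylpent-2-ene, via phosphorus ylide 15 (not isolated)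
Conditions: NaN(SiMe3)2, THF, −78 °C; then 14, −78 °C to rt
Reagents that add atoms: none
Why: Wittig olefination of an α-alkoxy ketone with a non-stabilised ylide is known to give the Z-trisubstituted allylic ether, with the incoming chain cis to the CH2O group.

Step 9
Reactants: 16 (2Z)-5-(TBS-oxy)-1-(TBDPS-oxy)-2-methylpent-2-ene
Product: 17 (3Z)-5-(TBDPS-oxy)-4-methylpent-3-en-1-ol
Conditions: PPTS (cat.), MeOH, rt
Reagents that add atoms: none
Why: Acid-catalysed methanolysis removes the primary TBS ether much faster than the TBDPS ether.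

Step 10
Reactants: 17 (3Z)-5-(TBDPS-oxy)-4-methylpent-3-en-1-ol
Product: 18 tert-butyl{[(2Z)-5-iodo-2-methylpent-2-en-1-yl]oxy}diphenylsilane
Conditions: I2, PPh3, imidazole, CH2Cl2, 0 °C
Reagents that add atoms: iodine, II
Why: Appel-type iodination converts the primary alcohol into the iodide without touching the alkene geometry.

Step 11
Reactants: 10 mixed malonate; 18 tert-butyl{[(2Z)-5-iodo-2-methylpent-2-en-1-yl]oxy}diphenylsilane
Product: 19 (2E,4R)-7-(TBS-oxy)-1-[(methoxycarbonyl)oxy]-4-methylhept-2-en-4-yl prop-2-en-1-yl 2-[(3Z)-5-(TBDPS-oxy)-4-methylpent-3-en-1-yl]propanedioate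
Conditions: NaH, THF/DMF, 0 °C; then 18, rt
Reagents that add atoms: none
Why: Malonic ester alkylation of the sodium enolate by the primary iodide attaches the C-1 side chain; the new malonate centre forms as a mixture, which does not matter because step 15 erases it.

Step 12
Reactants: 19 alkylated mixed malonate
Product: 20 (2E,4R)-7-(TBS-oxy)-1-[(methoxycarbonyl)oxy]-4-methylhept-2-en-4-yl prop-2-en-1-yl 2-hydroxy-2-[(3Z)-5-(TBDPS-oxy)-4-methylpent-3-en-1-yl]propanedioate
Conditions: KN(SiMe3)2, THF, −78 °C; 2-(phenylsulfonyl)-3-phenyloxaziridine, −78 °C; AcOH quench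
Reagents that add atoms: 2-(phenylsulfonyl)-3-phenyloxaziridine (Davis oxaziridine), O=S(=O)(c1ccccc1)N1OC1c1ccccc1
Why: Davis oxidation of the potassium malonate enolate places on the future C-1 the oxygen that becomes O-8 of the target.

Step 13
Reactants: 20 silyl-protected 2-hydroxymalonate
Product: 21 (2E,4R)-7-hydroxy-1-[(methoxycarbonyl)oxy]-4-methylhept-2-en-4-yl prop-2-en-1-yl 2-hydroxy-2-[(3Z)-5-(TBDPS-oxy)-4-methylpent-3-en-1-yl]propanedioate
Conditions: HF·pyridine, pyridine/THF, 0 °C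
Reagents that add atoms: none
Why: Fluoride cleaves the primary TBS ether selectively, while the bulkier TBDPS ether is retained.

Step 14
Reactants: 21 primary alcohol
Product: 22 (2E,4R)-1-[(methoxycarbonyl)oxy]-4-methyl-7-oxohept-2-en-4-yl prop-2-en-1-yl 2-hydroxy-2-[(3Z)-5-(TBDPS-oxy)-4-methylpent-3-en-1-yl]propanedioate
Conditions: Dess–Martin periodinane, CH2Cl2, 0 °C to rt
Reagents that add atoms: none
Why: Dess–Martin oxidation stops at the aldehyde and tolerates the tertiary hydroxyl, the carbonate and the alkenes.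

Step 15
Reactants: 22 aldehyde-bearing allyl 2-hydroxymalonate
Product: 24 (1R,2S,5R,9S)-9-ethenyl-2-hydroxy-5-methyl-1-[(3Z)-5-(TBDPS-oxy)-4-methylpent-3-en-1-yl]-6,8-dioxabicyclo[3.2.2]nonan-7-one, via allyl dioxanonecarboxylate 23 (not isolated)
Conditions: Pd2(dba)3·CHCl3 (2.5 mol %), DACH-phenyl Trost ligand (7.5 mol %; the enantiomer that delivers the (9S)-lactone), degassed THF (0.02 M), 0 °C to rt, then 45 °C
Reagents that add atoms: none
Why: Proposed new method: zerovalent palladium first ionises the primary allylic carbonate, the methoxide set free deprotonates the acidic 2-hydroxymalonate hydroxyl, and this oxygen attacks the internal terminus of the π-allyl unit (6-exo closure to 1,4-dioxan-2-one 23, O-8–C-9 bond); only now, with the α-oxygen etherified, do oxidative addition to the allyl ester and loss of CO2 deliver an allylpalladium lactone enolate located solely at C-1, although an enolisable aldehyde is present. The enolate carbon adds to the aldehyde across the ring in a 7-(enolendo)-exo-trig closure (C-1–C-2 bond) that completes the bicyclo[3.2.2] cage, after which the aldolate takes the proton of the methanol and methoxide removes the allyl group as allyl methyl ether. The closest known reactions are the Trost asymmetric allylic etherification and the palladium-catalysed decarboxylative aldol reaction of allyl β-keto carboxylates, extended here from ketone enolates to a malonate-derived lactone enolate and coupled with the etherification in one flask. C-9 is set by the chiral ligand (vinyl cis to the oxopropyl arm), C-1 by the tether, because the three-carbon bridge can only close on the ring face that carries the oxopropyl arm, and C-2 by a closed transition state in which the metal holds the aldehyde oxygen next to the enolate oxygen, so that the hydroxyl ends up syn to the lactone bridge and anti to O-8. The step needs the aldol to outrun C-allylation and protonation of the enolate and needs etherification to precede decarboxylation; the faster, irreversible ionisation of the carbonate, the intramolecular aldehyde and the low kinetic acidity of methanol towards palladium enolates should secure this.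

Step 16
Reactants: 25 but-2-yn-1-ol
Product: 27 (2Z)-3-iodobut-2-en-1-ol, via cyclic vinylalanate 26 (not isolated)
Conditions: NaAlH2(OCH2CH2OCH3)2, THF, 0 °C to rt; then I2, −78 °C
Reagents that add atoms: iodine, II
Why: Hydroxyl-directed trans-hydroalumination places aluminium on C-3 cis to the CH2O group, and iodinolysis with retention gives the (Z)-vinyl iodide.

Step 17
Reactants: 27 (2Z)-3-iodobut-2-en-1-ol
Product: 28 tert-butyl{[(2Z)-3-iodobut-2-en-1-yl]oxy}diphenylsilane
Conditions: TBDPSCl, imidazole, CH2Cl2, rt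
Reagents that add atoms: tert-butyldiphenylsilyl chloride, CC(C)(C)[Si](Cl)(c1ccccc1)c1ccccc1
Why: Silyl ether formation protects the allylic alcohol for the coupling.

Step 18
Reactants: 24 vinyl-substituted bicyclic lactone; 28 tert-butyl{[(2Z)-3-iodobut-2-en-1-yl]oxy}diphenylsilane
Product: 30 (1R,2S,5R,9S)-2-hydroxy-5-methyl-9-[(3Z)-5-(TBDPS-oxy)-3-methylpent-3-en-1-yl]-1-[(3Z)-5-(TBDPS-oxy)-4-methylpent-3-en-1-yl]-6,8-dioxabicyclo[3.2.2]nonan-7-one, via alkylborane 29 (not isolated)
Conditions: 9-BBN (3 equiv), THF, rt; then 28, PdCl2(dppf) (5 mol %), AsPh3, K3PO4 (aq), DMF, rt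
Reagents that add atoms: none
Why: 9-BBN hydroborates only the monosubstituted vinyl group, at its terminus, and B-alkyl Suzuki–Miyaura coupling with the vinyl iodide proceeds with retention of the (Z) geometry.

Step 19
Reactants: 30 bis-TBDPS ether
Product: 31 (1R,2S,5R,9S)-2-hydroxy-9-[(3Z)-5-hydroxy-3-methylpent-3-en-1-yl]-1-[(3Z)-5-hydroxy-4-methylpent-3-en-1-yl]-5-methyl-6,8-dioxabicyclo[3.2.2]nonan-7-one
Conditions: Bu4NF, AcOH, THF, rt
Reagents that add atoms: none
Why: Buffered fluoride desilylation frees both primary allylic alcohols and should leave the lactone and the four stereocentres intact.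

Compound list

1 | (R)-(−)-linalool, (3R)-3,7-dimethylocta-1,6-dien-3-ol | C=C[C@](C)(O)CCC=C(C)C | starting material
2 | (5R)-5-ethenyl-5-methyloxolan-2-ol (lactol, both anomers) | C=C[C@@]1(C)CCC(O)O1 | intermediate
3 | (4R)-4-methylhex-5-ene-1,4-diol | C=C[C@](C)(O)CCCO | intermediate
4 | (3R)-6-(TBS-oxy)-3-methylhex-1-en-3-ol | C=C[C@](C)(O)CCCO[Si](C)(C)C(C)(C)C | intermediate
5 | allyl methyl carbonate | C=CCOC(=O)OC | starting material
6 | (2E,4R)-7-(TBS-oxy)-4-hydroxy-4-methylhept-2-en-1-yl methyl carbonate | COC(=O)OC/C=C/[C@](C)(O)CCCO[Si](C)(C)C(C)(C)C | intermediate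
7 | Meldrum's acid, 2,2-dimethyl-1,3-dioxane-4,6-dione | CC1(C)OC(=O)CC(=O)O1 | starting material
8 | allyl alcohol | C=CCO | starting material
9 | allyl hydrogen malonate | OC(=O)CC(=O)OCC=C | intermediate
10 | (2E,4R)-7-(TBS-oxy)-1-[(methoxycarbonyl)oxy]-4-methylhept-2-en-4-yl prop-2-en-1-yl propanedioate | COC(=O)OC/C=C/[C@](C)(OC(=O)CC(=O)OCC=C)CCCO[Si](C)(C)C(C)(C)C | intermediate
11 | (3-bromopropoxy)(tert-butyl)dimethylsilane | BrCCCO[Si](C)(C)C(C)(C)C | starting material
12 | [3-(TBS-oxy)propyl]triphenylphosphonium bromide | [Br-].CC(C)(C)[Si](C)(C)OCCC[P+](c1ccccc1)(c1ccccc1)c1ccccc1 | intermediate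
13 | hydroxyacetone, 1-hydroxypropan-2-one | CC(=O)CO | starting material
14 | 1-(TBDPS-oxy)propan-2-one | CC(=O)CO[Si](c1ccccc1)(c1ccccc1)C(C)(C)C | intermediate
15 | [3-(TBS-oxy)propylidene]triphenylphosphorane | CC(C)(C)[Si](C)(C)OCCC=P(c1ccccc1)(c1ccccc1)c1ccccc1 | intermediate
16 | (2Z)-5-(TBS-oxy)-1-(TBDPS-oxy)-2-methylpent-2-ene | CC(C)(C)[Si](C)(C)OCC/C=C(/C)CO[Si](c1ccccc1)(c1ccccc1)C(C)(C)C | intermediate
17 | (3Z)-5-(TBDPS-oxy)-4-methylpent-3-en-1-ol | OCC/C=C(/C)CO[Si](c1ccccc1)(c1ccccc1)C(C)(C)C | intermediate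
18 | tert-butyl{[(2Z)-5-iodo-2-methylpent-2-en-1-yl]oxy}diphenylsilane | ICC/C=C(/C)CO[Si](c1ccccc1)(c1ccccc1)C(C)(C)C | intermediate
19 | (2E,4R)-7-(TBS-oxy)-1-[(methoxycarbonyl)oxy]-4-methylhept-2-en-4-yl prop-2-en-1-yl 2-[(3Z)-5-(TBDPS-oxy)-4-methylpent-3-en-1-yl]propanedioate (both epimers at the malonate carbon) | COC(=O)OC/C=C/[C@](C)(OC(=O)C(CC/C=C(/C)CO[Si](c1ccccc1)(c1ccccc1)C(C)(C)C)C(=O)OCC=C)CCCO[Si](C)(C)C(C)(C)C | intermediate
20 | (2E,4R)-7-(TBS-oxy)-1-[(methoxycarbonyl)oxy]-4-methylhept-2-en-4-yl prop-2-en-1-yl 2-hydroxy-2-[(3Z)-5-(TBDPS-oxy)-4-methylpent-3-en-1-yl]propanedioate (both epimers) | COC(=O)OC/C=C/[C@](C)(OC(=O)C(O)(CC/C=C(/C)CO[Si](c1ccccc1)(c1ccccc1)C(C)(C)C)C(=O)OCC=C)CCCO[Si](C)(C)C(C)(C)C | intermediate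
21 | (2E,4R)-7-hydroxy-1-[(methoxycarbonyl)oxy]-4-methylhept-2-en-4-yl prop-2-en-1-yl 2-hydroxy-2-[(3Z)-5-(TBDPS-oxy)-4-methylpent-3-en-1-yl]propanedioate (both epimers) | COC(=O)OC/C=C/[C@](C)(OC(=O)C(O)(CC/C=C(/C)CO[Si](c1ccccc1)(c1ccccc1)C(C)(C)C)C(=O)OCC=C)CCCO | intermediate
22 | (2E,4R)-1-[(methoxycarbonyl)oxy]-4-methyl-7-oxohept-2-en-4-yl prop-2-en-1-yl 2-hydroxy-2-[(3Z)-5-(TBDPS-oxy)-4-methylpent-3-en-1-yl]propanedioate (both epimers) | COC(=O)OC/C=C/[C@](C)(OC(=O)C(O)(CC/C=C(/C)CO[Si](c1ccccc1)(c1ccccc1)C(C)(C)C)C(=O)OCC=C)CCC=O | intermediate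
23 | prop-2-en-1-yl (5S,6R)-5-ethenyl-6-methyl-2-oxo-6-(3-oxopropyl)-3-[(3Z)-5-(TBDPS-oxy)-4-methylpent-3-en-1-yl]-1,4-dioxane-3-carboxylate (both epimers at C-3; vinyl cis to the oxopropyl arm) | C=C[C@@H]1OC(CC/C=C(/C)CO[Si](c2ccccc2)(c2ccccc2)C(C)(C)C)(C(=O)OCC=C)C(=O)O[C@]1(C)CCC=O | intermediate
24 | (1R,2S,5R,9S)-9-ethenyl-2-hydroxy-5-methyl-1-[(3Z)-5-(TBDPS-oxy)-4-methylpent-3-en-1-yl]-6,8-dioxabicyclo[3.2.2]nonan-7-one | C/C(=C/CC[C@@]12O[C@@H](C=C)[C@@](C)(CC[C@@H]1O)OC2=O)CO[Si](c1ccccc1)(c1ccccc1)C(C)(C)C | intermediate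
25 | but-2-yn-1-ol | CC#CCO | starting material
26 | sodium 2,2-bis(2-methoxyethoxy)-3-methyl-2,5-dihydro-1,2-oxaaluminol-2-uide (cyclic vinylalanate) | [Na+].CC1=CCO[Al-]1(OCCOC)OCCOC | intermediate
27 | (2Z)-3-iodobut-2-en-1-ol | C/C(I)=C/CO | intermediate
28 | tert-butyl{[(2Z)-3-iodobut-2-en-1-yl]oxy}diphenylsilane | C/C(I)=C/CO[Si](c1ccccc1)(c1ccccc1)C(C)(C)C | intermediate
29 | 9-{2-[(1R,2S,5R,9S)-2-hydroxy-5-methyl-7-oxo-1-[(3Z)-5-(TBDPS-oxy)-4-methylpent-3-en-1-yl]-6,8-dioxabicyclo[3.2.2]nonan-9-yl]ethyl}-9-borabicyclo[3.3.1]nonane | C/C(=C/CC[C@@]12O[C@@H](CCB3C4CCCC3CCC4)[C@@](C)(CC[C@@H]1O)OC2=O)CO[Si](c1ccccc1)(c1ccccc1)C(C)(C)C | intermediate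
30 | (1R,2S,5R,9S)-2-hydroxy-5-methyl-9-[(3Z)-5-(TBDPS-oxy)-3-methylpent-3-en-1-yl]-1-[(3Z)-5-(TBDPS-oxy)-4-methylpent-3-en-1-yl]-6,8-dioxabicyclo[3.2.2]nonan-7-one | C/C(=C/CC[C@@]12O[C@@H](CC/C(C)=C\CO[Si](c3ccccc3)(c3ccccc3)C(C)(C)C)[C@@](C)(CC[C@@H]1O)OC2=O)CO[Si](c1ccccc1)(c1ccccc1)C(C)(C)C | intermediate
31 | (1R,2S,5R,9S)-2-hydroxy-9-[(3Z)-5-hydroxy-3-methylpent-3-en-1-yl]-1-[(3Z)-5-hydroxy-4-methylpent-3-en-1-yl]-5-methyl-6,8-dioxabicyclo[3.2.2]nonan-7-one | C/C(=C/CC[C@@]12O[C@@H](CC/C(C)=C\CO)[C@@](C)(CC[C@@H]1O)OC2=O)CO | target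

Total step count: 19 steps.
Longest linear sequence: 11 steps (steps 1, 2, 3, 5, 11, 12, 13, 14, 15, 18, 19 from linalool; equally steps 6, 8, 9, 10, 11 to 15, 18, 19 from the bromide 11).

Steps most likely to fail

Step 15 (bears the label). The palladium-bound enolate may be allylated at carbon, or protonated by the methanol released in the first stage, before it can bridge the ring. The bridge may also close through an open transition state and give the C-2 epimer. Re-ionisation of the allylic ether may erode the ligand-set configuration at C-9. The fallback uses known chemistry, sets out from 20 and returns at 24. The allylic etherification is run alone on the silyl-protected 2-hydroxymalonate (same catalyst, rt) to give the allyl dioxanonecarboxylate F1. Decarboxylative hydrogenolysis of the allyl ester with Pd(PPh3)4 and HCO2H/Et3N gives the 3-alkyl-5-vinyl-1,4-dioxan-2-one F2. HF·pyridine gives the alcohol F3, and Dess–Martin periodinane gives the aldehyde F4. The bridge is then closed by a boron-enolate aldol (dicyclohexylboron triflate, Et3N, CH2Cl2, −78 °C). Boron enolates of 1,4-dioxan-2-ones are known to add to aldehydes through a Zimmerman–Traxler transition state, and this gives 24.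

Step 18. Transmetalation of the hindered alkylborane may be slow, so that protodeboronation and base-induced opening of the bridged lactone compete with the coupling. The fallback sets out from 24 and returns at 30. Hydroboration with 9-BBN and oxidation with NaBO3 give the primary alcohol F5. Iodination (I2, PPh3, imidazole) gives the primary iodide F6. Zinc insertion (Zn, LiCl, THF) and Negishi coupling with 28 (Pd(PPh3)4) then form the same bond without aqueous base and with retention of the (Z) geometry.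

Step 5. Acylation of the hindered tertiary allylic alcohol may be slower than N-acylurea formation from the half ester, and the tertiary allylic ester may ionise and eliminate during a long reaction. The fallback sets out from 6 and returns at 10. The alcohol is heated with Meldrum's acid 7 (toluene, 90 °C), so that the acylketene forms thermally without carbodiimide and gives the hydrogen malonate F7. O-allylation with allyl bromide and KHCO3 in DMF then gives 10.

Further compounds

F1 | step 15 | prop-2-en-1-yl (5S,6R)-5-ethenyl-6-methyl-2-oxo-6-[3-(TBS-oxy)propyl]-3-[(3Z)-5-(TBDPS-oxy)-4-methylpent-3-en-1-yl]-1,4-dioxane-3-carboxylate | C=C[C@@H]1OC(CC/C=C(/C)CO[Si](c2ccccc2)(c2ccccc2)C(C)(C)C)(C(=O)OCC=C)C(=O)O[C@]1(C)CCCO[Si](C)(C)C(C)(C)C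
F2 | step 15 | (5S,6R)-5-ethenyl-6-methyl-6-[3-(TBS-oxy)propyl]-3-[(3Z)-5-(TBDPS-oxy)-4-methylpent-3-en-1-yl]-1,4-dioxan-2-one | C=C[C@@H]1OC(CC/C=C(/C)CO[Si](c2ccccc2)(c2ccccc2)C(C)(C)C)C(=O)O[C@]1(C)CCCO[Si](C)(C)C(C)(C)C
F3 | step 15 | (5S,6R)-5-ethenyl-6-(3-hydroxypropyl)-6-methyl-3-[(3Z)-5-(TBDPS-oxy)-4-methylpent-3-en-1-yl]-1,4-dioxan-2-one | C=C[C@@H]1OC(CC/C=C(/C)CO[Si](c2ccccc2)(c2ccccc2)C(C)(C)C)C(=O)O[C@]1(C)CCCO
F4 | step 15 | 3-{(2R,3S)-3-ethenyl-2-methyl-6-oxo-5-[(3Z)-5-(TBDPS-oxy)-4-methylpent-3-en-1-yl]-1,4-dioxan-2-yl}propanal | C=C[C@@H]1OC(CC/C=C(/C)CO[Si](c2ccccc2)(c2ccccc2)C(C)(C)C)C(=O)O[C@]1(C)CCC=O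
F5 | step 18 | (1R,2S,5R,9S)-2-hydroxy-9-(2-hydroxyethyl)-5-methyl-1-[(3Z)-5-(TBDPS-oxy)-4-methylpent-3-en-1-yl]-6,8-dioxabicyclo[3.2.2]nonan-7-one | C/C(=C/CC[C@@]12O[C@@H](CCO)[C@@](C)(CC[C@@H]1O)OC2=O)CO[Si](c1ccccc1)(c1ccccc1)C(C)(C)C
F6 | step 18 | (1R,2S,5R,9S)-2-hydroxy-9-(2-iodoethyl)-5-methyl-1-[(3Z)-5-(TBDPS-oxy)-4-methylpent-3-en-1-yl]-6,8-dioxabicyclo[3.2.2]nonan-7-one | C/C(=C/CC[C@@]12O[C@@H](CCI)[C@@](C)(CC[C@@H]1O)OC2=O)CO[Si](c1ccccc1)(c1ccccc1)C(C)(C)C
F7 | step 5 | 3-{[(2E,4R)-7-(TBS-oxy)-1-[(methoxycarbonyl)oxy]-4-methylhept-2-en-4-yl]oxy}-3-oxopropanoic acid | COC(=O)OC/C=C/[C@](C)(OC(=O)CC(=O)O)CCCO[Si](C)(C)C(C)(C)C
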